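I start from the early readings of the south run, which is this same flask followed so far.

| flask | starting material | second substrate | precatalyst | remark | time |
|---|---|---|---|---|---|
| south | 0.19 M | 0.152 M | 19 µM | the very flask that is asked about, followed so far |  |
| flask | 0.19 M | 0.152 M | 19 µM |  | 3.0 h |

- south (time / min: target / %, starting material / %): 15.0: 48.4, 45.1; 30.0: 65.2, 26.4; 50.0: 65.0, 22.3; 60.0: 66.6, 19.5; 80.0: 66.8, 20.1; 90.0: 67.0, 20.4; 120: 66.9, 20.1

(scatter of a reading: 1 percentage point)

- green: at 3.0 h take out 90 % of the target then present, then wait 1.5 h
- amber: at 3.0 h add precatalyst, 100 % of the amount charged, then wait 1.5 h
- blue: at 3.0 h add second substrate, 50.0 % of the amount charged, then wait 1.5 h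
- teal: change nothing and wait 1.5 h more

- target taken out counts as made
- the earlier runs were read with a standard deviation of 1 percentage point
- additions bring no volume worth counting

* target, in percent of the starting material first charged, at 3.0 h
* what to do for the largest gain in target; "none" if nothing gains more than 2 percentage points (green / amber / blue / teal / none)
* target present, with what was taken out counted in, in percent of the starting material first charged, after amber
* target present, with what was taken out counted in, in percent of the starting material first charged, after teal

1. At 15.0 min the south flask has lost 54.9 % of its starting material and holds 48.4 % target. I divide one by the other and read 88.2 % at that time.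

2. At 120 min the south flask has consumed 79.9 % of its starting material. The second substrate charge is 80.0 % of the starting material charge. The two match, so I take second substrate, reacting one to one, as the limiting reagent.

3. The return, target present per unit of starting material consumed, is 83.7 % at that reading.

4. Return times the second substrate share gives 67.0 % at 3.0 h. Teal and amber bring no second substrate. The target reads 66.6 % at 60.0 min and 66.9 % at 120 min, so I expect both to stay there.

5. Blue adds second substrate worth 40.0 % of the starting material charged, more than the 20.1 % still read. So the remaining starting material limits, and the gain is 17 percentage points. I leave green unreckoned.

6. The weak link is the return itself, which slips from early to late. Between 30.0 min and 120 min the step ratio reads 27.0 %, from small differences. Even that return gives blue 5.4 points, above the margin.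

The forecast gives 66.9 % now, 67 % after amber, 66.9 % after teal, and chooses blue. Of teal and amber it says “nothing is left to react”.

The flask gives 67.2 % at 3.0 h, 67.2 % after amber and 67.2 % after teal, and blue gains 17 points.

    target ⇌ isomer of the product (K = 0.190, k = 4.70 × 10⁻⁴ /s)
    starting material + enzyme ⇌ starting complex (K = 7.20 /M, k = 13000 /M/s)
    ternary complex → enzyme + target (k = 270 /s)
    second substrate + starting complex ⇌ ternary complex (K = 6.10 /M, k = 2600 /M/s)
    second substrate + precatalyst → enzyme + spent reagent (k = 0.00380 /M/s)

At 180 min the flask also holds 12.8 % isomer of the product. The return on the 20 % of starting material left gives 17 points. A neighbour flask charged with 0.76 M of starting material has second substrate worth 20.0 % of it, and 0 % of that second substrate is left at 180 min. The return predicts 16.7 % target there, and that neighbour flask holds 16.8 %.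

(The numbers in the tables stem from a simulated flask from invented constants, noise included.)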